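# Synthesis proposal for CID53356209: (4+1) annulation of an ortho-quinone methide with a chiral sulfonium benzylide

## Analysis of the target

The target (31) is a sesquineolignan. A guaiacylglycerol chain (ring A, C7–C8–C9) is tied through the oxygen on C8 to C4 of a syringyl ring B. Ring B sits on C2 of a 2,3-dihydrobenzofuran whose benzo ring C carries OMe at C7 and CHO at C5, with CH2OH on C3. There are four stereocentres in two pairs that ring B insulates from each other: C2/C3 are 2R,3S (aryl and CH2OH trans) and C7/C8 are 7S,8R (erythro, anti in the zigzag drawing), so each pair needs its own source of absolute configuration. The sensitive groups are: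

- the aryl aldehyde, which excludes late hydride reagents and makes late hydrogenolysis unsafe;
- the para-hydroxybenzylic alcohol at C7, which ionises with acid;
- the benzylic C2–O1 bond, which is open to hydrogenolysis and acid, and to base once the ring B phenol is free, because the ring C phenoxide para to CHO is a good leaving group;
- the free phenol.

Three things make the synthesis hard. The trans ring must be made enantioselectively with an oxygenated one-carbon arm at C3. A secondary alkyl aryl ether must be formed to a phenol flanked by two methoxy groups with erythro configuration, whereas boron glycolate aldols give the syn (threo) series. The protecting groups must allow a last step that is neither acidic nor reductive. The strategy rests on one feature: O1, C7a, C3a and C3 are the atoms of an ortho-quinone methide of ring C whose exocyclic carbon C3 bears the CH2O group, and C2 with ring B is a benzylic one-carbon unit, so the five-membered ring is a (4+1) sum.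

## Retrosynthetic reasoning

**31 from 30.** No skeletal bond is cut. All four hydroxyls of 31 are carried as silyl ethers in 30, so the synthesis ends with one buffered fluoride treatment that touches neither the aldehyde, nor the C7 carbinol, nor the C2–O1 bond.

**30 from 20 and 29.** The C8–O bond to ring B is cut. This divides the molecule into two halves of similar size, each with one stereo pair, and lets the chain be made with reagent control away from the ring system. The forward reaction is a substitution at C8 by the phenol of 20 with inversion. The chain partner 29 must therefore be the threo alcohol (1S,2S), the series a boron aldol gives directly. The aldehyde and the other silyl ether of 20 are spectators.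

**29 from 24 and 22.** The C7–C8 bond is cut as an auxiliary-controlled syn glycolate aldol, which sets both centres at once to give 26. The benzyl group of 24 marks O8, so that after reductive removal of the auxiliary (27) and silylation of O7 and O9 (28) only O8 is freed (29). Imide 24 comes from 23, and aldehyde 22 from 21.

**20 from 17.** Two functional-group changes. The C5–CHO bond is cut back to C5–Br (19 from 17 through aryllithium 18), because a bromide survives the base of the ring-forming step where an aldehyde would not. The ring B phenol is revealed from its allyl ether (20 from 19) under neutral conditions that spare the aldehyde and the C2–O1 bond. Benzyl is avoided on ring B, so no hydrogenolysis is ever run on the dihydrobenzofuran.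

**17 from 5 and 13.** This is the key disconnection: C2–C3 and O1–C2 are cut together. Ring C keeps O1 and C3 as a masked ortho-quinone methide (14, released from sulfone 5). C2 arrives with ring B as the benzylide 15 of sulfonium salt 13. One step makes the ring, two skeletal bonds and both ring stereocentres from a racemic and a non-racemic fragment of comparable size. The forward reaction must add the ylide to the exocyclic carbon faster than 14 tautomerises, choose one face of the ylide, and close trans.

**5 from 1.** The C–S bond is cut back to the benzylic alcohol 4, the silyl ether to diol 3, and the C3–CH2O bond to aldehyde 1 plus a hydroxymethyl anion equivalent (through 2). A silicon-based Grignard reagent is chosen for this because it tolerates the free phenol and the aryl bromide. The CH2O arm is silylated from the start, so it needs no exchange later.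

**13 from 9 and 12.** The S–CH2 bond is cut. Bromide 9 comes from 6 by allylation (7), reduction (8) and bromination. The C2-symmetric sulfide 12 comes from diol 10 through dimesylate 11 by double inversion.

## Alternatives that were turned down

**Alternative 1:** para-quinone methide cyclisation of an open-chain phenol.

- Disconnection: only O1–C2 is cut. C3 is already stereodefined in the 2,3-diarylpropanol A4.
- Forward key step: Ag2O oxidises the syringyl phenol of A4 to the para-quinone methide at C2, and the ring C phenol adds to it, giving A1.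
- For: A1 carries the free ring B phenol, the aldehyde and the silylated CH2O arm. It differs from 20 only in the silyl group, and is reached without the two steps (11 and 12) that the chosen route spends after ring formation. No phenol protection is needed, and the formyl group makes the ring C phenol the less oxidisable one.
- Against: A4 needs its own asymmetric synthesis (alkylation of an arylacetic acid derivative with a benzylic halide under auxiliary control, then reduction), several steps through a readily enolised centre. C2 is then set only by substrate control from one CH2OSi group on a planar quinone methide. The quinone methide has a doubly activated hydrogen on C3 and can tautomerise to the stilbene. A1 is itself a syringyl phenol with a benzylic C2–H and can be oxidised again.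
- Comparison: on endgame economy this alternative is as strong as or stronger than the chosen route. The chosen route offers both ring stereocentres from one reagent-controlled step, no oxidant in the presence of electron-rich phenols, and a chiral controller that is recovered.

**Alternative 2:** dearomative 1,2-boronate migration on a benzofuran.

- Disconnection: C2–aryl and C3–allyl are cut on the aromatic benzofuran A5.
- Forward key step: A5 is lithiated at C2 and combined with boronic ester A6 to a boronate. A chiral π-allyl complex of palladium (from zerovalent Pd2(dba)3, BINAP and an allyl ester) attacks C3 while ring B migrates from boron to C2, giving A2. No ring is closed.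
- For: three components, catalytic asymmetric induction, flat and simple building blocks, both centres in one step. On convergence and on catalytic use of chirality it is as strong as or stronger than a stoichiometric sulfide.
- Against: A2 has boron on C2 and an allyl group on C3. The target needs H on C2, which means a stereoretentive protodeboronation of a tertiary, doubly benzylic, α-oxygenated boronic ester, a substrate that can instead lose the ring oxygen. The allyl group must be cut down by two carbons (isomerisation, oxidative cleavage, reduction) through an epimerisable α-aryl aldehyde and with oxidants next to electron-rich arenes. The acetal and silyl ether then still have to be exchanged.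
- Comparison: the chosen route places the correct one-carbon CH2O arm and the C2–H directly and needs no excision. It gives up catalytic asymmetric induction for a recoverable stoichiometric sulfide.

**Alternative 3:** oxidative ring contraction of a flavanone.

- Disconnection: the C3–C3a bond is traced back to the C4–C4a bond of flavanone A7.
- Forward key step: PhI(OAc)2 (iodine in its trivalent state) and H2SO4 in HC(OMe)3 convert A7 to the trans ester A3. The ring C aryl carbon shifts from the carbonyl carbon to C3 and the six-membered ring contracts.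
- For: A7 comes from a chalcone in two steps, and asymmetric flavanone cyclisations exist. The ester of A3 has the right carbon count and reduces to CH2OH. A3 has the same bromide as 17, so it would join the chosen endgame after reduction, silylation and exchange of the benzyl ether. On paper it reaches the bromo dihydrobenzofuran in fewer steps than the chosen route.
- Against: the only stereocentre of A7 (C2) is labile. It opens to the chalcone by retro-oxa-Michael reaction, and with a trialkoxyaryl ring B the C2–O bond also ionises in the strong acid the step needs, so enantiopurity can erode before contraction. An electron-rich ring B competes as the migrating group (isoflavone formation) and is exposed to an electrophilic oxidant.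
- Comparison: the chosen route forms both centres under mild base in a step after which neither can epimerise, and keeps strong acid and oxidants away from the trioxygenated rings. It pays for this with a longer fragment synthesis.

Key step: step 10

## Route

Assumption: sulfide 12 (2R,5R) steers the benzylide to the face that ends as 2R, as the same ylide does in carbonyl epoxidation. If the sense were opposite, the enantiomeric sulfide from (2R,5R)-hexane-2,5-diol would be used with no other change.

Step 1
Reactants: 1 5-bromo-2-hydroxy-3-methoxybenzaldehyde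
Product: 3 1-(5-bromo-2-hydroxy-3-methoxyphenyl)ethane-1,2-diol (racemic), via silane adduct 2 (not isolated)
Conditions: (iPrO)Me2SiCH2MgCl (2.5 equiv, from the chloride and Mg), THF, 0 °C → rt; then KF, KHCO3, 30% H2O2, THF/MeOH, rt
Reagents that add atoms: [(isopropoxydimethylsilyl)methyl]magnesium chloride, CC(C)O[Si](C)(C)C[Mg]Cl (the CH2 carbon); hydrogen peroxide, OO (the primary oxygen)
Why: Grignard addition to the aldehyde followed by Tamao oxidation of the C–Si bond is the standard nucleophilic hydroxymethylation; one equivalent of reagent is spent on the phenol, and a Grignard reagent does not exchange with the aryl bromide.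

Step 2
Reactants: 3 1-(5-bromo-2-hydroxy-3-methoxyphenyl)ethane-1,2-diol
Product: 4 4-bromo-2-{2-[(tert-butyldiphenylsilyl)oxy]-1-hydroxyethyl}-6-methoxyphenol (racemic)
Conditions: TBDPSCl (1.05 equiv), imidazole, DMF, 0 °C
Reagents that add atoms: tert-butyl(chloro)diphenylsilane, CC(C)(C)[Si](Cl)(c1ccccc1)c1ccccc1
Why: Selective O-silylation: the bulky chloride should take the primary hydroxyl well ahead of the benzylic one and of the phenol, which is flanked on both sides and hydrogen-bonded; one equivalent keeps the phenol free.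

Step 3
Reactants: 4 4-bromo-2-{2-[(tert-butyldiphenylsilyl)oxy]-1-hydroxyethyl}-6-methoxyphenol
Product: 5 4-bromo-2-{2-[(tert-butyldiphenylsilyl)oxy]-1-(4-methylbenzenesulfonyl)ethyl}-6-methoxyphenol (racemic)
Conditions: TolSO2H (2 equiv), CH2Cl2, rt
Reagents that add atoms: 4-methylbenzenesulfinic acid, Cc1ccc(S(=O)O)cc1
Why: Acid-promoted benzylic substitution (SN1 type): the ortho-hydroxybenzylic alcohol ionises to the protonated quinone methide and sulfinate is captured at sulfur, the usual entry to 2-(1-sulfonylalkyl)phenols; the primary TBDPS ether is chosen because it withstands the weak acid.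

Step 4
Reactants: 6 4-hydroxy-3,5-dimethoxybenzaldehyde (syringaldehyde)
Product: 7 3,5-dimethoxy-4-(prop-2-en-1-yloxy)benzaldehyde
Conditions: allyl bromide, K2CO3, DMF, rt
Reagents that add atoms: allyl bromide, C=CCBr
Why: Williamson etherification of an acidic phenoxide; the allyl group is chosen because it is later removed without hydrogen, acid or strong base.

Step 5
Reactants: 7 3,5-dimethoxy-4-(prop-2-en-1-yloxy)benzaldehyde
Product: 8 [3,5-dimethoxy-4-(prop-2-en-1-yloxy)phenyl]methanol
Conditions: NaBH4, MeOH, 0 °C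
Reagents that add atoms: none
Why: Borohydride reduction of an aryl aldehyde; nothing else in 7 is reducible.

Step 6
Reactants: 8 [3,5-dimethoxy-4-(prop-2-en-1-yloxy)phenyl]methanol
Product: 9 5-(bromomethyl)-1,3-dimethoxy-2-(prop-2-en-1-yloxy)benzene
Conditions: PBr3 (0.4 equiv), Et2O, 0 °C
Reagents that add atoms: phosphorus tribromide, BrP(Br)Br
Why: Conversion of an electron-rich benzylic alcohol to the bromide through the phosphite ester; the bromide is used at once because it is reactive.

Step 7
Reactants: 10 (2S,5S)-hexane-2,5-diol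
Product: 11 (2S,5S)-hexane-2,5-diyl dimethanesulfonate
Conditions: MsCl, Et3N, CH2Cl2, −20 → 0 °C
Reagents that add atoms: methanesulfonyl chloride, CS(=O)(=O)Cl
Why: O-Sulfonylation leaves both stereocentres untouched.

Step 8
Reactants: 11 (2S,5S)-hexane-2,5-diyl dimethanesulfonate
Product: 12 (2R,5R)-2,5-dimethylthiolane
Conditions: Na2S·9H2O, DMSO, rt; distillation
Reagents that add atoms: sodium sulfide, [Na+].[Na+].[S-2]
Why: Two SN2 displacements by sulfur, the second a 5-exo-tet closure, invert both centres, so the S,S dimesylate gives the R,R sulfide.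

Step 9
Reactants: 9 5-(bromomethyl)-1,3-dimethoxy-2-(prop-2-en-1-yloxy)benzene; 12 (2R,5R)-2,5-dimethylthiolane
Product: 13 (2R,5R)-1-[3,5-dimethoxy-4-(prop-2-en-1-yloxy)benzyl]-2,5-dimethylthiolan-1-ium tetrafluoroborate
Conditions: AgBF4, CH2Cl2, 0 °C → rt, dark
Reagents that add atoms: silver tetrafluoroborate, [Ag+].F[B-](F)(F)F
Why: S-Alkylation of the hindered sulfide is driven by precipitation of AgBr; the C2 symmetry of 12 makes its two sulfur lone pairs equivalent, so a single salt forms.

Step 10
Reactants: 5 4-bromo-2-{2-[(tert-butyldiphenylsilyl)oxy]-1-(4-methylbenzenesulfonyl)ethyl}-6-methoxyphenol; 13 (2R,5R)-1-[3,5-dimethoxy-4-(prop-2-en-1-yloxy)benzyl]-2,5-dimethylthiolan-1-ium tetrafluoroborate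
Product: 17 (2R,3S)-5-bromo-3-{[(tert-butyldiphenylsilyl)oxy]methyl}-2-[3,5-dimethoxy-4-(prop-2-en-1-yloxy)phenyl]-7-methoxy-2,3-dihydro-1-benzofuran, via ortho-quinone methide 14 (not isolated), via sulfonium benzylide 15 (not isolated), via anti betaine 16 (not isolated)
Conditions: Cs2CO3 (3 equiv), 13 (1.5 equiv), CH2Cl2, −20 °C → rt
Reagents that add atoms: none
Why: Cs2CO3 deprotonates the phenol of 5, which expels sulfinate to give quinone methide 14, and deprotonates 13 to the semi-stabilised benzylide 15; the ylide carbon adds to the exocyclic carbon of 14 (C2–C3 bond), ring C rearomatises to the phenoxide betaine 16, and the phenoxide displaces the sulfide at C2 with inversion (O1–C2 bond), a 5-exo-tet closure of the O1–C2–C3–C3a–C7a ring. The closest known reaction is the base-mediated (4+1) annulation of ortho-quinone methides from 2-(1-sulfonylalkyl)phenols with sulfonium ylides to trans-2,3-dihydrobenzofurans, including variants with chiral sulfides. C2 is controlled by the C2-symmetric thiolane: one methyl group fixes the ylide conformation and the other shields one face, as in aldehyde epoxidation by the same benzylide, and after the invertive closure the open face becomes 2R. C3 is set in the same C–C bond formation relative to C2: the anti betaine, in which ring B and the CH2OSi arm avoid each other in the rotamer needed for backside attack, gives the trans ring and hence 3S. The step needs addition to outrun tautomerisation of 14 to the 2-(2-silyloxyvinyl)phenol; this is secured by releasing 14 slowly at low temperature from the sulfone while the ylide is in excess. It also needs the addition to be irreversible, which the regained aromaticity of ring C provides; the allyl and silyl ethers and the aryl bromide are inert to carbonate.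

Step 11
Reactants: 17 (2R,3S)-5-bromo-3-{[(tert-butyldiphenylsilyl)oxy]methyl}-2-[3,5-dimethoxy-4-(prop-2-en-1-yloxy)phenyl]-7-methoxy-2,3-dihydro-1-benzofuran
Product: 19 (2R,3S)-3-{[(tert-butyldiphenylsilyl)oxy]methyl}-2-[3,5-dimethoxy-4-(prop-2-en-1-yloxy)phenyl]-7-methoxy-2,3-dihydro-1-benzofuran-5-carbaldehyde, via aryllithium 18 (not isolated)
Conditions: nBuLi (1.1 equiv), THF, −78 °C; DMF, −78 → 0 °C; H2O
Reagents that add atoms: N,N-dimethylformamide, CN(C)C=O
Why: Bromine–lithium exchange followed by formylation with DMF; at −78 °C the exchange is far faster than any deprotonation of the allyl ether or of the ring C–H bonds, and 17 has no acidic hydrogen.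

Step 12
Reactants: 19 (2R,3S)-3-{[(tert-butyldiphenylsilyl)oxy]methyl}-2-[3,5-dimethoxy-4-(prop-2-en-1-yloxy)phenyl]-7-methoxy-2,3-dihydro-1-benzofuran-5-carbaldehyde
Product: 20 (2R,3S)-3-{[(tert-butyldiphenylsilyl)oxy]methyl}-2-(4-hydroxy-3,5-dimethoxyphenyl)-7-methoxy-2,3-dihydro-1-benzofuran-5-carbaldehyde
Conditions: Pd(PPh3)4 (5 mol %), morpholine, THF, rt
Reagents that add atoms: none
Why: Tsuji–Trost deallylation: zerovalent palladium ionises the aryl allyl ether and morpholine takes the allyl group; the weak amine leaves the phenol largely un-ionised, which protects the C2–O1 bond from opening to a para-quinone methide, and any hemiaminal at the aldehyde reverts on work-up.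

Step 13
Reactants: 21 4-hydroxy-3-methoxybenzaldehyde (vanillin)
Product: 22 4-[(tert-butyldimethylsilyl)oxy]-3-methoxybenzaldehyde
Conditions: TBSCl, imidazole, DMF, rt
Reagents that add atoms: tert-butyl(chloro)dimethylsilane, CC(C)(C)[Si](C)(C)Cl
Why: Routine phenol silylation; the silyl ether is chosen so that ring A is unmasked in the final fluoride step.

Step 14
Reactants: 23 (4R)-4-benzyl-1,3-oxazolidin-2-one
Product: 24 (4R)-4-benzyl-3-[(benzyloxy)acetyl]-1,3-oxazolidin-2-one
Conditions: nBuLi, THF, −78 °C; BnOCH2COCl, −78 → 0 °C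
Reagents that add atoms: (benzyloxy)acetyl chloride, O=C(Cl)COCc1ccccc1
Why: N-Acylation of the lithiated oxazolidinone.

Step 15
Reactants: 24 (4R)-4-benzyl-3-[(benzyloxy)acetyl]-1,3-oxazolidin-2-one; 22 4-[(tert-butyldimethylsilyl)oxy]-3-methoxybenzaldehyde
Product: 26 (4R)-4-benzyl-3-[(2R,3S)-2-(benzyloxy)-3-{4-[(tert-butyldimethylsilyl)oxy]-3-methoxyphenyl}-3-hydroxypropanoyl]-1,3-oxazolidin-2-one, via boron enolate 25 (not isolated)
Conditions: Bu2BOTf, Et3N, CH2Cl2, −78 → 0 °C; 22, −78 → 0 °C; pH 7 buffer, MeOH, H2O2
Reagents that add atoms: none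
Why: Evans syn glycolate aldol: the Z boron enolate reacts through a closed chair transition state on the face away from the benzyl group of the auxiliary, which sets C8 (2R) and C7 (3S) together; syn here is the threo series, which is what the later inversion at C8 requires.

Step 16
Reactants: 26 (4R)-4-benzyl-3-[(2R,3S)-2-(benzyloxy)-3-{4-[(tert-butyldimethylsilyl)oxy]-3-methoxyphenyl}-3-hydroxypropanoyl]-1,3-oxazolidin-2-one
Product: 27 (1S,2S)-2-(benzyloxy)-1-{4-[(tert-butyldimethylsilyl)oxy]-3-methoxyphenyl}propane-1,3-diol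
Conditions: LiBH4, MeOH (1 equiv), THF, 0 °C
Reagents that add atoms: none
Why: Reductive cleavage of the imide to the primary alcohol frees the auxiliary for recovery; neither stereocentre is touched (the descriptor at C8 changes only because the CIP order changes).

Step 17
Reactants: 27 (1S,2S)-2-(benzyloxy)-1-{4-[(tert-butyldimethylsilyl)oxy]-3-methoxyphenyl}propane-1,3-diol
Product: 28 (1S,2S)-2-(benzyloxy)-1,3-bis[(tert-butyldimethylsilyl)oxy]-1-{4-[(tert-butyldimethylsilyl)oxy]-3-methoxyphenyl}propane
Conditions: TBSOTf (2.5 equiv), 2,6-lutidine, CH2Cl2, −78 → 0 °C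
Reagents that add atoms: tert-butyldimethylsilyl trifluoromethanesulfonate, CC(C)(C)[Si](C)(C)OS(=O)(=O)C(F)(F)F
Why: The silyl triflate silylates the primary and the hindered benzylic hydroxyl alike; O8 stays marked by its benzyl group.

Step 18
Reactants: 28 (1S,2S)-2-(benzyloxy)-1,3-bis[(tert-butyldimethylsilyl)oxy]-1-{4-[(tert-butyldimethylsilyl)oxy]-3-methoxyphenyl}propane
Product: 29 (1S,2S)-1,3-bis[(tert-butyldimethylsilyl)oxy]-1-{4-[(tert-butyldimethylsilyl)oxy]-3-methoxyphenyl}propan-2-ol
Conditions: H2 (1 atm), Pd(OH)2/C, EtOAc, rt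
Reagents that add atoms: none
Why: Hydrogenolysis of the alkyl benzyl ether in a neutral, aprotic solvent leaves the silyl ethers, including the benzylic one, in place; this is the only hydrogenolysis of the route and it is run on a fragment without aldehyde or dihydrobenzofuran.

Step 19
Reactants: 20 (2R,3S)-3-{[(tert-butyldiphenylsilyl)oxy]methyl}-2-(4-hydroxy-3,5-dimethoxyphenyl)-7-methoxy-2,3-dihydro-1-benzofuran-5-carbaldehyde; 29 (1S,2S)-1,3-bis[(tert-butyldimethylsilyl)oxy]-1-{4-[(tert-butyldimethylsilyl)oxy]-3-methoxyphenyl}propan-2-ol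
Product: 30 (2R,3S)-2-{4-[(1S,2R)-1,3-bis[(tert-butyldimethylsilyl)oxy]-1-{4-[(tert-butyldimethylsilyl)oxy]-3-methoxyphenyl}propan-2-yl]oxy-3,5-dimethoxyphenyl}-3-{[(tert-butyldiphenylsilyl)oxy]methyl}-7-methoxy-2,3-dihydro-1-benzofuran-5-carbaldehyde
Conditions: PPh3, DIAD, 29 (1.3 equiv), toluene, 0 °C → rt
Reagents that add atoms: none
Why: Mitsunobu etherification: the alkoxyphosphonium ion of 29 is displaced by the phenoxide of 20 in an SN2 step, so C8 inverts from the threo (1S,2S) alcohol to the erythro (1S,2R) ether while C7 is untouched; 20 has no other hydroxyl and its aldehyde is inert.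

Step 20
Reactants: 30 (2R,3S)-2-{4-[(1S,2R)-1,3-bis[(tert-butyldimethylsilyl)oxy]-1-{4-[(tert-butyldimethylsilyl)oxy]-3-methoxyphenyl}propan-2-yl]oxy-3,5-dimethoxyphenyl}-3-{[(tert-butyldiphenylsilyl)oxy]methyl}-7-methoxy-2,3-dihydro-1-benzofuran-5-carbaldehyde
Product: 31 (2R,3S)-2-{4-[(1S,2R)-1,3-dihydroxy-1-(4-hydroxy-3-methoxyphenyl)propan-2-yl]oxy-3,5-dimethoxyphenyl}-3-(hydroxymethyl)-7-methoxy-2,3-dihydro-1-benzofuran-5-carbaldehyde (the target)
Conditions: TBAF, AcOH (1:1, excess), THF, 0 °C → rt
Reagents that add atoms: none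
Why: Global fluoride desilylation of the aryl, benzylic and two primary silyl ethers; buffering with AcOH keeps the liberated phenoxide and the aldehyde out of strongly basic conditions, and no acid strong enough to ionise C7 or C2 is present.

## Compound list

1 | 5-bromo-2-hydroxy-3-methoxybenzaldehyde | COc1cc(Br)cc(C=O)c1O | starting material
2 | 4-bromo-2-{1-hydroxy-2-[isopropoxy(dimethyl)silyl]ethyl}-6-methoxyphenol (racemic) | COc1cc(Br)cc(C(O)C[Si](C)(C)OC(C)C)c1O | intermediate
3 | 1-(5-bromo-2-hydroxy-3-methoxyphenyl)ethane-1,2-diol (racemic) | COc1cc(Br)cc(C(O)CO)c1O | intermediate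
4 | 4-bromo-2-{2-[(tert-butyldiphenylsilyl)oxy]-1-hydroxyethyl}-6-methoxyphenol (racemic) | COc1cc(Br)cc(C(O)CO[Si](c2ccccc2)(c2ccccc2)C(C)(C)C)c1O | intermediate
5 | 4-bromo-2-{2-[(tert-butyldiphenylsilyl)oxy]-1-(4-methylbenzenesulfonyl)ethyl}-6-methoxyphenol (racemic) | COc1cc(Br)cc(C(CO[Si](c2ccccc2)(c2ccccc2)C(C)(C)C)S(=O)(=O)c2ccc(C)cc2)c1O | intermediate
6 | 4-hydroxy-3,5-dimethoxybenzaldehyde (syringaldehyde) | COc1cc(C=O)cc(OC)c1O | starting material
7 | 3,5-dimethoxy-4-(prop-2-en-1-yloxy)benzaldehyde | COc1cc(C=O)cc(OC)c1OCC=C | intermediate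
8 | [3,5-dimethoxy-4-(prop-2-en-1-yloxy)phenyl]methanol | COc1cc(CO)cc(OC)c1OCC=C | intermediate
9 | 5-(bromomethyl)-1,3-dimethoxy-2-(prop-2-en-1-yloxy)benzene | COc1cc(CBr)cc(OC)c1OCC=C | intermediate
10 | (2S,5S)-hexane-2,5-diol | C[C@H](O)CC[C@H](C)O | starting material
11 | (2S,5S)-hexane-2,5-diyl dimethanesulfonate | C[C@H](OS(C)(=O)=O)CC[C@H](C)OS(C)(=O)=O | intermediate
12 | (2R,5R)-2,5-dimethylthiolane | C[C@@H]1CC[C@@H](C)S1 | intermediate
13 | (2R,5R)-1-[3,5-dimethoxy-4-(prop-2-en-1-yloxy)benzyl]-2,5-dimethylthiolan-1-ium tetrafluoroborate | C[C@@H]1CC[C@@H](C)[S+]1Cc1cc(OC)c(OCC=C)c(OC)c1.F[B-](F)(F)F | intermediate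
14 | (6E)-4-bromo-6-{2-[(tert-butyldiphenylsilyl)oxy]ethylidene}-2-methoxycyclohexa-2,4-dien-1-one (ortho-quinone methide, drawn as the expected E isomer) | COC1=CC(Br)=C/C(=C\CO[Si](c2ccccc2)(c2ccccc2)C(C)(C)C)C1=O | intermediate
15 | (2R,5R)-1-{[3,5-dimethoxy-4-(prop-2-en-1-yloxy)phenyl]methanidyl}-2,5-dimethylthiolan-1-ium (sulfonium benzylide) | C[C@@H]1CC[C@@H](C)[S+]1[CH-]c1cc(OC)c(OCC=C)c(OC)c1 | intermediate
16 | 4-bromo-2-[(1S,2S)-3-[(tert-butyldiphenylsilyl)oxy]-1-[3,5-dimethoxy-4-(prop-2-en-1-yloxy)phenyl]-1-[(2R,5R)-2,5-dimethylthiolan-1-ium-1-yl]propan-2-yl]-6-methoxyphenolate (anti betaine) | COc1cc([C@H]([C@H](CO[Si](c2ccccc2)(c2ccccc2)C(C)(C)C)c2cc(Br)cc(OC)c2[O-])[S+]2[C@H](C)CC[C@H]2C)cc(OC)c1OCC=C | intermediate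
17 | (2R,3S)-5-bromo-3-{[(tert-butyldiphenylsilyl)oxy]methyl}-2-[3,5-dimethoxy-4-(prop-2-en-1-yloxy)phenyl]-7-methoxy-2,3-dihydro-1-benzofuran | COc1cc([C@@H]2Oc3c(OC)cc(Br)cc3[C@H]2CO[Si](c2ccccc2)(c2ccccc2)C(C)(C)C)cc(OC)c1OCC=C | intermediate
18 | [(2R,3S)-3-{[(tert-butyldiphenylsilyl)oxy]methyl}-2-[3,5-dimethoxy-4-(prop-2-en-1-yloxy)phenyl]-7-methoxy-2,3-dihydro-1-benzofuran-5-yl]lithium | COc1cc([C@@H]2Oc3c(OC)cc([Li])cc3[C@H]2CO[Si](c2ccccc2)(c2ccccc2)C(C)(C)C)cc(OC)c1OCC=C | intermediate
19 | (2R,3S)-3-{[(tert-butyldiphenylsilyl)oxy]methyl}-2-[3,5-dimethoxy-4-(prop-2-en-1-yloxy)phenyl]-7-methoxy-2,3-dihydro-1-benzofuran-5-carbaldehyde | COc1cc([C@@H]2Oc3c(OC)cc(C=O)cc3[C@H]2CO[Si](c2ccccc2)(c2ccccc2)C(C)(C)C)cc(OC)c1OCC=C | intermediate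
20 | (2R,3S)-3-{[(tert-butyldiphenylsilyl)oxy]methyl}-2-(4-hydroxy-3,5-dimethoxyphenyl)-7-methoxy-2,3-dihydro-1-benzofuran-5-carbaldehyde | COc1cc([C@@H]2Oc3c(OC)cc(C=O)cc3[C@H]2CO[Si](c2ccccc2)(c2ccccc2)C(C)(C)C)cc(OC)c1O | intermediate
21 | 4-hydroxy-3-methoxybenzaldehyde (vanillin) | COc1cc(C=O)ccc1O | starting material
22 | 4-[(tert-butyldimethylsilyl)oxy]-3-methoxybenzaldehyde | COc1cc(C=O)ccc1O[Si](C)(C)C(C)(C)C | intermediate
23 | (4R)-4-benzyl-1,3-oxazolidin-2-one | O=C1OC[C@@H](Cc2ccccc2)N1 | starting material
24 | (4R)-4-benzyl-3-[(benzyloxy)acetyl]-1,3-oxazolidin-2-one | O=C1OC[C@@H](Cc2ccccc2)N1C(=O)COCc1ccccc1 | intermediate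
25 | (4R)-4-benzyl-3-[(1Z)-2-(benzyloxy)-1-[(dibutylboranyl)oxy]ethenyl]-1,3-oxazolidin-2-one (boron enolate) | CCCCB(CCCC)O/C(=C\OCc1ccccc1)N1C(=O)OC[C@H]1Cc1ccccc1 | intermediate
26 | (4R)-4-benzyl-3-[(2R,3S)-2-(benzyloxy)-3-{4-[(tert-butyldimethylsilyl)oxy]-3-methoxyphenyl}-3-hydroxypropanoyl]-1,3-oxazolidin-2-one | COc1cc([C@H](O)[C@H](C(=O)N2C(=O)OC[C@H]2Cc2ccccc2)OCc2ccccc2)ccc1O[Si](C)(C)C(C)(C)C | intermediate
27 | (1S,2S)-2-(benzyloxy)-1-{4-[(tert-butyldimethylsilyl)oxy]-3-methoxyphenyl}propane-1,3-diol | COc1cc([C@H](O)[C@H](CO)OCc2ccccc2)ccc1O[Si](C)(C)C(C)(C)C | intermediate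
28 | (1S,2S)-2-(benzyloxy)-1,3-bis[(tert-butyldimethylsilyl)oxy]-1-{4-[(tert-butyldimethylsilyl)oxy]-3-methoxyphenyl}propane | COc1cc([C@H](O[Si](C)(C)C(C)(C)C)[C@H](CO[Si](C)(C)C(C)(C)C)OCc2ccccc2)ccc1O[Si](C)(C)C(C)(C)C | intermediate
29 | (1S,2S)-1,3-bis[(tert-butyldimethylsilyl)oxy]-1-{4-[(tert-butyldimethylsilyl)oxy]-3-methoxyphenyl}propan-2-ol | COc1cc([C@H](O[Si](C)(C)C(C)(C)C)[C@H](CO[Si](C)(C)C(C)(C)C)O)ccc1O[Si](C)(C)C(C)(C)C | intermediate
30 | (2R,3S)-2-{4-[(1S,2R)-1,3-bis[(tert-butyldimethylsilyl)oxy]-1-{4-[(tert-butyldimethylsilyl)oxy]-3-methoxyphenyl}propan-2-yl]oxy-3,5-dimethoxyphenyl}-3-{[(tert-butyldiphenylsilyl)oxy]methyl}-7-methoxy-2,3-dihydro-1-benzofuran-5-carbaldehyde | COc1cc([C@H](O[Si](C)(C)C(C)(C)C)[C@@H](CO[Si](C)(C)C(C)(C)C)Oc2c(OC)cc([C@@H]3Oc4c(OC)cc(C=O)cc4[C@H]3CO[Si](c3ccccc3)(c3ccccc3)C(C)(C)C)cc2OC)ccc1O[Si](C)(C)C(C)(C)C | intermediate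
31 | (2R,3S)-2-{4-[(1S,2R)-1,3-dihydroxy-1-(4-hydroxy-3-methoxyphenyl)propan-2-yl]oxy-3,5-dimethoxyphenyl}-3-(hydroxymethyl)-7-methoxy-2,3-dihydro-1-benzofuran-5-carbaldehyde | COc1cc([C@H](O)[C@@H](CO)Oc2c(OC)cc([C@@H]3Oc4c(OC)cc(C=O)cc4[C@H]3CO)cc2OC)ccc1O | target

## Step count and least certain steps

Total step count: 20. Longest linear sequence: 9 steps (steps 4, 5, 6, 9, 10, 11, 12, 19, 20, from syringaldehyde 6).

**Step 10 (key step).** Two processes are most likely to fail. The quinone methide 14 may tautomerise to the vinylphenol faster than the hindered, only partly formed benzylide adds. The ylide may add with poor facial selectivity, because the sense and level of induction are taken over from carbonyl epoxidation and not from quinone methides.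
Fallback, from 9 and 5, back at 17: bromide 9 is alkylated onto tetrahydrothiophene with AgBF4 to give the achiral salt 1-[3,5-dimethoxy-4-(prop-2-en-1-yloxy)benzyl]thiolan-1-ium tetrafluoroborate F1. Its small, unbranched ylide forms and adds faster under the same Cs2CO3 conditions with 5 and should give the racemic trans product, that is 17 together with its (2S,3R) enantiomer F2. Preparative chromatography on a chiral stationary phase then gives 17. Stereocontrol passes from the reagent to a resolution, and the ring-forming chemistry stays the same.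

**Step 19.** The substitution may stall, because the phenol of 20 is flanked by two methoxy groups and is only weakly acidic, and the carbinol of 29 sits between two silyloxy-bearing carbons. The activated alcohol may then eliminate or be captured by the hydrazide.
Fallback, from 6 and 29, back at 30: the ether bond is made earlier on syringaldehyde 6, whose phenol is para to CHO and about three pK units more acidic.
- Mitsunobu reaction of 6 with 29 (PPh3, DIAD) gives 4-{[(1S,2R)-1,3-bis[(tert-butyldimethylsilyl)oxy]-1-{4-[(tert-butyldimethylsilyl)oxy]-3-methoxyphenyl}propan-2-yl]oxy}-3,5-dimethoxybenzaldehyde F3.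
- NaBH4 gives the benzylic alcohol F4.
- CBr4/PPh3 gives the benzylic bromide F5.
- Sulfide 12 and AgBF4 give the sulfonium salt F6.
- Annulation of F6 with 5 under the conditions of step 10 gives the bromo dihydrobenzofuran F7.
- nBuLi then DMF gives 30.

**Step 3.** Ionisation is slowed by the β-oxygen. Longer exposure to acid may then start a hydride shift to the arylacetaldehyde with ring closure to a benzofuran, or loss of the silyl group.
Fallback, from 4, back at 5: Mitsunobu thioetherification of 4 with 4-methylbenzenethiol (PPh3, DIAD; the thiol is far more acidic than the phenol) gives 4-bromo-2-{2-[(tert-butyldiphenylsilyl)oxy]-1-[(4-methylphenyl)sulfanyl]ethyl}-6-methoxyphenol F8. Oxidation with mCPBA (2 equiv, NaHCO3, CH2Cl2, 0 °C) gives 5 without any acid.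

**Step 1.** The magnesium phenoxide chelate may add the Grignard reagent incompletely, or the β-hydroxysilane may undergo Peterson elimination during the oxidation.
Fallback, from 1, back at 3: Wittig methylenation of 1 with excess Ph3P=CH2 (from the phosphonium bromide and KOtBu) gives 4-bromo-2-ethenyl-6-methoxyphenol F9. Dihydroxylation with catalytic OsO4 and NMO in acetone/water gives 3.

## Further compounds

F1 | step 10 | 1-[3,5-dimethoxy-4-(prop-2-en-1-yloxy)benzyl]thiolan-1-ium tetrafluoroborate | C=CCOc1c(OC)cc(C[S+]2CCCC2)cc1OC.F[B-](F)(F)F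
F2 | step 10 | (2S,3R)-5-bromo-3-{[(tert-butyldiphenylsilyl)oxy]methyl}-2-[3,5-dimethoxy-4-(prop-2-en-1-yloxy)phenyl]-7-methoxy-2,3-dihydro-1-benzofuran | COc1cc([C@H]2Oc3c(OC)cc(Br)cc3[C@@H]2CO[Si](c2ccccc2)(c2ccccc2)C(C)(C)C)cc(OC)c1OCC=C
F3 | step 19 | 4-{[(1S,2R)-1,3-bis[(tert-butyldimethylsilyl)oxy]-1-{4-[(tert-butyldimethylsilyl)oxy]-3-methoxyphenyl}propan-2-yl]oxy}-3,5-dimethoxybenzaldehyde | COc1cc([C@H](O[Si](C)(C)C(C)(C)C)[C@@H](CO[Si](C)(C)C(C)(C)C)Oc2c(OC)cc(C=O)cc2OC)ccc1O[Si](C)(C)C(C)(C)C
F4 | step 19 | (4-{[(1S,2R)-1,3-bis[(tert-butyldimethylsilyl)oxy]-1-{4-[(tert-butyldimethylsilyl)oxy]-3-methoxyphenyl}propan-2-yl]oxy}-3,5-dimethoxyphenyl)methanol | COc1cc([C@H](O[Si](C)(C)C(C)(C)C)[C@@H](CO[Si](C)(C)C(C)(C)C)Oc2c(OC)cc(CO)cc2OC)ccc1O[Si](C)(C)C(C)(C)C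
F5 | step 19 | 5-(bromomethyl)-2-{[(1S,2R)-1,3-bis[(tert-butyldimethylsilyl)oxy]-1-{4-[(tert-butyldimethylsilyl)oxy]-3-methoxyphenyl}propan-2-yl]oxy}-1,3-dimethoxybenzene | COc1cc([C@H](O[Si](C)(C)C(C)(C)C)[C@@H](CO[Si](C)(C)C(C)(C)C)Oc2c(OC)cc(CBr)cc2OC)ccc1O[Si](C)(C)C(C)(C)C
F6 | step 19 | (2R,5R)-1-(4-{[(1S,2R)-1,3-bis[(tert-butyldimethylsilyl)oxy]-1-{4-[(tert-butyldimethylsilyl)oxy]-3-methoxyphenyl}propan-2-yl]oxy}-3,5-dimethoxybenzyl)-2,5-dimethylthiolan-1-ium tetrafluoroborate | COc1cc([C@H](O[Si](C)(C)C(C)(C)C)[C@@H](CO[Si](C)(C)C(C)(C)C)Oc2c(OC)cc(C[S+]3[C@H](C)CC[C@H]3C)cc2OC)ccc1O[Si](C)(C)C(C)(C)C.F[B-](F)(F)F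
F7 | step 19 | (2R,3S)-2-{4-[(1S,2R)-1,3-bis[(tert-butyldimethylsilyl)oxy]-1-{4-[(tert-butyldimethylsilyl)oxy]-3-methoxyphenyl}propan-2-yl]oxy-3,5-dimethoxyphenyl}-5-bromo-3-{[(tert-butyldiphenylsilyl)oxy]methyl}-7-methoxy-2,3-dihydro-1-benzofuran | COc1cc([C@H](O[Si](C)(C)C(C)(C)C)[C@@H](CO[Si](C)(C)C(C)(C)C)Oc2c(OC)cc([C@@H]3Oc4c(OC)cc(Br)cc4[C@H]3CO[Si](c3ccccc3)(c3ccccc3)C(C)(C)C)cc2OC)ccc1O[Si](C)(C)C(C)(C)C
F8 | step 3 | 4-bromo-2-{2-[(tert-butyldiphenylsilyl)oxy]-1-[(4-methylphenyl)sulfanyl]ethyl}-6-methoxyphenol (racemic) | COc1cc(Br)cc(C(CO[Si](c2ccccc2)(c2ccccc2)C(C)(C)C)Sc2ccc(C)cc2)c1O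
F9 | step 1 | 4-bromo-2-ethenyl-6-methoxyphenol | COc1cc(Br)cc(C=C)c1O
A1 | alternative 1 | (2R,3S)-3-{[(tert-butyldimethylsilyl)oxy]methyl}-2-(4-hydroxy-3,5-dimethoxyphenyl)-7-methoxy-2,3-dihydro-1-benzofuran-5-carbaldehyde | COc1cc([C@@H]2Oc3c(OC)cc(C=O)cc3[C@H]2CO[Si](C)(C)C(C)(C)C)cc(OC)c1O
A2 | alternative 2 | (2R,3R)-3-allyl-2-[3,5-dimethoxy-4-(triisopropylsilyloxy)phenyl]-5-(1,3-dioxolan-2-yl)-7-methoxy-2-(4,4,5,5-tetramethyl-1,3,2-dioxaborolan-2-yl)-2,3-dihydro-1-benzofuran | COc1cc([C@]2(B3OC(C)(C)C(C)(C)O3)Oc3c(OC)cc(C4OCCO4)cc3[C@H]2CC=C)cc(OC)c1O[Si](C(C)C)(C(C)C)C(C)C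
A3 | alternative 3 | methyl (2R,3R)-2-[4-(benzyloxy)-3,5-dimethoxyphenyl]-5-bromo-7-methoxy-2,3-dihydro-1-benzofuran-3-carboxylate | COc1cc([C@@H]2Oc3c(OC)cc(Br)cc3[C@H]2C(=O)OC)cc(OC)c1OCc1ccccc1
A4 | alternative 1 | 3-[(2S)-1-[(tert-butyldimethylsilyl)oxy]-3-(4-hydroxy-3,5-dimethoxyphenyl)propan-2-yl]-4-hydroxy-5-methoxybenzaldehyde | COc1cc(C[C@H](CO[Si](C)(C)C(C)(C)C)c2cc(C=O)cc(OC)c2O)cc(OC)c1O
A5 | alternative 2 | 5-(1,3-dioxolan-2-yl)-7-methoxy-1-benzofuran | COc1cc(C2OCCO2)cc2ccoc12
A6 | alternative 2 | 2-[3,5-dimethoxy-4-(triisopropylsilyloxy)phenyl]-4,4,5,5-tetramethyl-1,3,2-dioxaborolane | COc1cc(B2OC(C)(C)C(C)(C)O2)cc(OC)c1O[Si](C(C)C)(C(C)C)C(C)C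
A7 | alternative 3 | (2R)-2-[4-(benzyloxy)-3,5-dimethoxyphenyl]-6-bromo-8-methoxy-2,3-dihydro-4H-chromen-4-one | COc1cc([C@H]2CC(=O)c3cc(Br)cc(OC)c3O2)cc(OC)c1OCc1ccccc1
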